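The alpha run is down to 0.0771 of its first rate by its last interval, as read from the readings. In this flask, starting material and partner give product over a free catalyst. I take the first rate as the mean over the first 10 min, which gives 0.00294 M min⁻¹.

| flask | starting material | partner | free catalyst | time |
|---|---|---|---|---|
| alpha | 0.250 M | 0.750 M | 0.0200 M |  |
| theta | 0.250 M | 1.50 M | 0.0200 M |  |
| delta | 0.250 M | 0.750 M | 0.0100 M |  |
| epsilon | 0.0500 M | 0.750 M | 0.0200 M | 58 min |

| run | time / min | [product] / M |
|---|---|---|
| alpha run | 3.3 | 0.0103 |
| alpha run | 10 | 0.0294 |
| alpha run | 19 | 0.0483 |
| alpha run | 30 | 0.0638 |
| alpha run | 43 | 0.0755 |
| alpha run | 58 | 0.0789 |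
| theta run | 3.3 | 0.0118 |
| theta run | 10 | 0.0298 |
| theta run | 19 | 0.0489 |
| theta run | 30 | 0.0678 |
| theta run | 43 | 0.0786 |
| theta run | 58 | 0.0828 |
| delta run | 3.3 | 0.0043 |
| delta run | 10 | 0.0161 |
| delta run | 19 | 0.0246 |
| delta run | 30 | 0.0358 |
| delta run | 43 | 0.0465 |
| delta run | 58 | 0.0497 |

(each reading ± 8 × 10⁻⁴ M)

- Overall: starting material + partner -> product, with free catalyst as catalyst.
- Constant volume, constant temperature.
- A reading of a species includes what of it is bound.
- "The second partner" is partner.
- An order is taken over about fifteen percent of the charge, up and down.

1. the power of [partner] that the first rate follows, about the charge of the alpha run; measure it at two percent of starting material made into product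
2. the power of [free catalyst] that the first rate follows, about the charge of the alpha run; measure it at two percent of starting material made into product
3. product in the epsilon run at 58 min, as a share of the starting material charged

I work with the fraction left. At 58 min the share of the alpha charge of starting material not read as product is 0.684, so the rate has come down further than that share. A rate proportional to that share comes down by that factor, and the readings hold a further factor of 0.113. At the start, doubling the partner in the theta run multiplies the first rate by 1.01, and halving the free catalyst in the delta run multiplies it by 0.548.

The slowing adds up to one number per run. Dividing the mean rate over the whole 58 min by the first rate gives 0.463 for the alpha run and 0.532 for the delta run. I call this the kept share, and product at the end is first rate times time times kept share. As read, the delta run starts slower than the alpha run and keeps more.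

No run varies the starting material, so the first rate of the epsilon run is the weak point. My own reckoning takes it proportional to c(starting material), which gives 5.88 × 10⁻⁴ M min⁻¹. That is slower than the delta run, so I use the delta share. The product is then 0.0182 M, or 36.3% of the charge.

The forecast gives 0.1 (from −0.05 to 0.3) for the partner, 0.9 (from 0.7 to 1.1) for the free catalyst, and 52% (from 30% to 90%) for the epsilon run. That last figure is above mine, and it adds: “Weaker substrate dependence would push it higher”.

The simulation gives 0.062 for the order in the partner, 1.0 for the order in the free catalyst, and 76.3% for the epsilon run.

    free catalyst + starting material → loaded catalyst + by-product (2.934 M⁻¹ min⁻¹)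
    loaded catalyst + partner → product + free catalyst (5.274 M⁻¹ min⁻¹)
    2 starting material ⇌ idle substrate dimer, settled at all times (16.00 M⁻¹)
    2 partner → lost reagent (0.4206 M⁻¹ min⁻¹)

Read backwards through the delta kept share, the epsilon product needs a first rate of 0.00124 M min⁻¹. That is 0.422 of the alpha rate, not 0.200, and it amounts to a power of 0.539 in c(starting material) over this step down. Starting material pairs with itself into idle substrate dimer, and the run without that pairing shows the effect: because of the pairing, the apparent order in c(starting material) is 0.57 rather than 0.81.

The numbers in the tables are calculated from invented constants, and the scatter is random.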